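All runs come from a simulation with constants of no real substance; the scatter is artificial.

At late times the winter run, which is this very flask followed so far, has nearly stopped, so the useful question is what has stopped it.

- winter: starting material 0.083 M; partner 0.149 M; second substrate 0.083 M; free catalyst 83 µM; impurity 34 µM; the very flask that is asked about, followed so far
- flask: starting material 0.083 M; partner 0.149 M; second substrate 0.0830 M; free catalyst 83 µM; impurity 34 µM; time 8.0 d
winter run (percent of the starting material charged)

| time / d | target / % | starting material / % |
|---|---|---|
| 0.417 | 25.3 | 73.7 |
| 1.25 | 40.9 | 58.1 |
| 2.50 | 48.1 | 50.7 |
| 4.00 | 49.9 | 48.8 |
| 5.00 | 51.5 | 48.9 |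
| 6.00 | 51.7 | 47.7 |

(each reading ± 0.5 percentage points)
- Thursday's: change nothing and wait 8.0 d more
- Sunday's: at 8.0 d add partner, 100% of the amount charged, then wait 8.0 d
- Tuesday's: at 8.0 d take out 90% of the target then present, then wait 8.0 d
- Friday's: at 8.0 d add free catalyst, 50.0% of the amount charged, then wait 8.0 d
- target that was removed still counts
- the analysis behind the earlier runs scatters by 0.5 percentage points, standard deviation
- reactions considered so far: starting material + partner + free catalyst -> free catalyst + target; second substrate + partner + free catalyst -> free catalyst + second product; partner -> decomposed reagent; free catalyst + impurity -> spent catalyst
- additions bring no volume worth counting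
- target, in percent of the starting material first charged, at 8.0 d
- which option adds most target ("none" when 2 percentage points or less is all one gets) (Thursday's / Sunday's / Tuesday's / Friday's / none)
- target present, with what was taken out counted in, in percent of the starting material first charged, after Tuesday's
- target present, with what was taken out counted in, in percent of the starting material first charged, after Friday's

The quantity to count is the turnover number, meaning target made per live catalyst. Each impurity takes one free catalyst, and c(impurity) is smaller than c(free catalyst), so live catalyst stands at 49.0 µM.

The first row of the table reads 429 turnovers, which is 1030 d⁻¹. The last row reads 876 turnovers per live catalyst. Between the last rows but two and the last, the readings give 15.2 d⁻¹, far slower than at the start.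

Target needs starting material, partner and free catalyst together. Starting material still reads 47.7%, and free catalyst stays at 49.0 µM or above, so the fall must lie in partner.

This reckoning therefore holds target near the last reading, 51.7%, at 8.0 d. Sunday's brings fresh partner, 100% of the amount charged, and the first charge has so far been read at 876 turnovers. Partner also feeds second product and decomposed reagent, so this reckoning expects Sunday's to add target but to leave part of the 808 turnovers held in the remaining starting material unused, whereas Thursday's, Tuesday's and Friday's bring no partner.

The forecast gives 52.2%, chooses Sunday's, and puts Tuesday's at 52.4% and Friday's at 52.5%, on the ground that “Partner is the likely limit”.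

The flask gives 51.3% and Sunday's as the best option, adding 34 percentage points, while Tuesday's ends at 51.4% and Friday's at 51.4%.

    starting material + partner + free catalyst → free catalyst + target (k = 84.0 L² mol⁻² min⁻¹)
    second substrate + partner + free catalyst → free catalyst + second product (k = 110 L² mol⁻² min⁻¹)
    partner → decomposed reagent (k = 3.30 × 10⁻⁴ min⁻¹)
    free catalyst + impurity → spent catalyst (k = 230 L mol⁻¹ min⁻¹)

The half-life of starting material by the target step is 0.46 d with everything as charged, but 2900 d at 8.00 d, against a further wait of 8.0 d. Partner, the limiting reagent, is down to 0.027% of its charge there, which, counted wholly as target, comes to 0.827 turnovers per live catalyst against the 876 already counted.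

In a neighbour flask with 1.4 × 10⁻⁵ M of impurity, the same count per live catalyst gives 72.8% target. The computed neighbour flask stands at 56.5%, which is 680 turnovers, fewer than in this flask, with 0.0096% of its partner left.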